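**Strategy.** The route rests on disconnecting both ring C–O bonds (C1–O and C4–O) at once. It exploits the fact that the C1 and C4 oxygens of the cyclohexane ring are cis to each other and both trans to the C6 side chain, which is what a dioxygen bridge added to one face of a cyclohexa-1,3-diene delivers. The key step is a [4+2] cycloaddition of singlet oxygen to (R)-p-mentha-1,5,8-triene 5, made from (R)-carvone by a Shapiro reaction. It forms both C–O bonds, the peroxide ring and the C1 and C4 stereocentres in one operation. The isopropenyl group then becomes a trans-fused lactone that differentiates C1–O from C4–O, sets C7 by equilibration and is extended to the C8–C11 chain.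

Key step: step 3

Numbering used for every compound: ring C1 (angelate oxygen), C2 (CH2), C3 (methyl), C4 (hydroxyl), C5 (CH2), C6 (side chain); chain C7 (methyl), C8, C9 (acetate), C10=C11. In carvone 1 the carbonyl carbon is C2, the alkene is C3=C4 and the stereocentre is C6.

**Step 1**
Reactants: 1 (R)-(−)-carvone; 2 p-toluenesulfonohydrazide
Product: 3 carvone tosylhydrazone
Conditions: EtOH, AcOH (cat.), 25 °C
Reagents that add atoms: none
Why: Hydrazone formation by acid-catalysed condensation at the C2 ketone should give the crystalline tosylhydrazone, with the NHTs group expected on the side of the C1 methylene and the C6 stereocentre untouched.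

**Step 2**
Reactants: 3 carvone tosylhydrazone
Product: 5 (R)-5-isopropenyl-2-methylcyclohexa-1,3-diene, via vinyllithium 4 (not isolated)
Conditions: MeLi (2.5 equiv), Et2O, 0 → 25 °C; then H2O, 0 °C
Reagents that add atoms: none
Why: Shapiro reaction: MeLi removes N–H and then a C1–H syn to the sulfonamide nitrogen, the dianion loses sulfinate and dinitrogen to give the C2 vinyllithium, and protonation gives the C1=C2 alkene conjugated with C3=C4 without involving the remote C6 stereocentre.

**Step 3**
Reactants: 5 (R)-5-isopropenyl-2-methylcyclohexa-1,3-diene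
Product: 6 (1R,4R,7S)-5-methyl-7-(prop-1-en-2-yl)-2,3-dioxabicyclo[2.2.2]oct-5-ene (O–O bridge from C1 to C4, anti to the C6 isopropenyl group)
Conditions: O2, meso-tetraphenylporphyrin (cat.), CH2Cl2, visible light, −30 °C
Reagents that add atoms: dioxygen (O=O)
Why: Photosensitised singlet oxygen adds to the ring-locked s-cis diene C1=C2–C3=C4 in a concerted suprafacial [4+2] cycloaddition, the closest known reaction being the dye-sensitised photooxygenation of alpha-phellandrene-type cyclohexa-1,3-dienes to bicyclic endoperoxides. The six-membered 3,6-dihydro-1,2-dioxine ring (O–C1–C2=C3–C4–O) closes by cycloaddition, both C–O bonds forming in the same event on one face of the diene, which gives the 2,3-dioxabicyclo[2.2.2]octene. C1 and C4 become stereocentres whose oxygens are necessarily cis to each other, and their absolute sense is set by the C6 stereocentre, whose isopropenyl group shields its own face of the adjacent terminus C1. The step needs attack anti to C6 and cycloaddition in preference to ene reactions: the first rests only on this allylic substituent, so a moderate bias is expected and the syn adduct is removed by chromatography here; the second is secured by the cisoid diene, which should react much faster than the 1,1-disubstituted isopropenyl alkene, and by the low temperature.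

**Step 4**
Reactants: 6 endoperoxide
Product: 7 cis-ene-diol (3-methyl-6-isopropenylcyclohex-2-ene-1,4-diol, both OH cis to each other and trans to the isopropenyl group)
Conditions: thiourea (2 equiv), MeOH, 0 → 25 °C
Reagents that add atoms: none
Why: Reductive cleavage of the peroxide O–O bond by thiourea (sulfur attacks oxygen) leaves both C–O bonds, hence the C1 and C4 configurations, and both alkenes untouched.

**Step 5**
Reactants: 7 cis-ene-diol
Product: 9 ene-triol (C8 primary alcohol, C7 epimer mixture), via borane adduct 8 (not isolated)
Conditions: 9-BBN (3.5 equiv), THF, 0 → 25 °C; then NaOH (aq), H2O2, 0 → 25 °C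
Reagents that add atoms: hydrogen peroxide (OO)
Why: Hydroboration–oxidation: after the two hydroxyls have become borinates, 9-BBN should place boron on the terminal carbon C8 of the 1,1-disubstituted alkene much faster than it attacks the trisubstituted, oxygen-flanked ring alkene, and alkaline peroxide gives the primary alcohol; C7 is formed without a safeguard here and both epimers go on to step 8.

**Step 6**
Reactants: 9 ene-triol
Product: 12 enone lactone (C4 ketone, C2=C3, lactone C1–O–C8(=O), trans-fused), via lactol 10 (not isolated), via hydroxy lactone 11 (not isolated)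
Conditions: [Cu(MeCN)4]OTf (5 mol %), 2,2'-bipyridine (5 mol %), TEMPO (5 mol %), N-methylimidazole (10 mol %), MeCN, air, 25 °C; then ABNO (9-azabicyclo[3.3.1]nonane N-oxyl, 5 mol %), air, 25 °C
Reagents that add atoms: none
Why: Copper/nitroxyl aerobic alcohol oxidation: the TEMPO system oxidises only the primary C8 alcohol, the aldehyde is trapped by the C1 hydroxyl (the only one that can reach it, as a five-membered trans-fused lactol) and oxidised on to the lactone, after which the less hindered nitroxyl ABNO lets the same copper catalyst oxidise the remaining secondary allylic C4 alcohol to the enone, so that C1–O and C4–O are differentiated.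

**Step 7**
Reactants: 12 enone lactone
Product: 13 saturated keto lactone (C3 and C7 epimer mixture)
Conditions: Cu(OAc)2·H2O (5 mol %), 1,2-bis(diphenylphosphino)benzene (5 mol %), (EtO)2MeSiH (2 equiv), t-BuOH (2 equiv), toluene, 25 °C
Reagents that add atoms: none
Why: Copper hydride conjugate reduction: the phosphine-ligated Cu–H adds hydride to C2 of the enone and t-BuOH protonates the copper enolate at C3, which leaves lactone, ketone and the allylic C1–O bond intact (no hydrogenolysis, as could occur over palladium); the C3 configuration formed here is not relied on.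

**Step 8**
Reactants: 13 saturated keto lactone
Product: 14 keto lactone with C3 methyl equatorial (cis to C1–O) and C7 methyl cis to H6
Conditions: KOt-Bu (0.5 equiv), t-BuOH–THF, 25 °C; then aq. NH4Cl
Reagents that add atoms: none
Why: Base-mediated epimerisation through the ketone enolate (C3) and the lactone enolate (C7) under thermodynamic control should place the C3 methyl equatorial on the chair locked by the trans ring fusion and the C7 methyl cis to H6, where it avoids the near-eclipsed contact with C5; both are the target configurations, and minor epimers are separated and resubmitted.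

**Step 9**
Reactants: 14 keto lactone
Product: 15 hydroxy lactone (axial C4–OH, cis to the C3 methyl and to C1–O)
Conditions: LiBH(s-Bu)3 (L-Selectride, 1.2 equiv), THF, −78 °C; then H2O
Reagents that add atoms: none
Why: Diastereoselective ketone reduction with a bulky hydride: L-Selectride attacks the locked 2-methylcyclohexanone from the equatorial direction and should give the axial C4 alcohol, while the lactone is not reduced at −78 °C.

**Step 10**
Reactants: 15 hydroxy lactone
Product: 16 C4 TBS ether of the lactone
Conditions: TBSOTf, 2,6-lutidine, CH2Cl2, −78 → 0 °C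
Reagents that add atoms: tert-butyldimethylsilyl triflate (CC(C)(C)[Si](C)(C)OS(=O)(=O)C(F)(F)F)
Why: Silylation with the silyl triflate protects the hindered axial C4 hydroxyl as a TBS ether that survives the hydride, organozinc, borane and acylation steps that follow.

**Step 11**
Reactants: 16 TBS ether lactone
Product: 17 diol (C1–OH and primary C8–OH, C4–OTBS)
Conditions: LiAlH4, THF, 0 °C; then H2O, aq. NaOH
Reagents that add atoms: none
Why: Hydride reduction of the lactone with LiAlH4 releases the C1 hydroxyl and the primary C8 alcohol faster than any enolisation at C7, so no stereocentre changes and the TBS ether is retained.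

**Step 12**
Reactants: 17 diol
Product: 19 primary iodide with C1–OTES and C4–OTBS, via iodo alcohol 18 (not isolated)
Conditions: I2, PPh3, imidazole, CH2Cl2, 0 °C; then TESCl, DMAP (cat.), 0 → 25 °C
Reagents that add atoms: iodine (II); chlorotriethylsilane (CC[Si](Cl)(CC)CC)
Why: Appel iodination converts the less hindered primary C8 alcohol through its alkoxyphosphonium salt into the iodide by SN2 displacement, and immediate TES ether formation at the secondary C1 hydroxyl in the same flask keeps the gamma-iodo alcohol from closing to a tetrahydrofuran.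

**Step 13**
Reactants: 19 iodide; 20 3-methylbut-2-enoyl chloride
Product: 22 enone (C9 ketone, C10=C11), via alkylzinc iodide 21 (not isolated)
Conditions: Zn dust, LiCl, THF, 40 °C; then Pd(PPh3)4 (5 mol %), THF, 0 → 25 °C
Reagents that add atoms: none
Why: LiCl-assisted zinc insertion into the primary C–I bond gives an alkylzinc iodide that tolerates both silyl ethers, and Negishi-type acylation (zerovalent palladium inserts into the C–Cl bond, transmetallation, reductive elimination) forms the C8–C9 bond; the beta,beta-disubstituted enone is a poor conjugate acceptor.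

**Step 14**
Reactants: 22 enone
Product: 23 (9R) allylic alcohol
Conditions: (S)-2-methyl-CBS-oxazaborolidine (0.5 equiv), catecholborane, toluene, −78 °C; then MeOH, aq. NaHCO3
Reagents that add atoms: none
Why: Corey–Bakshi–Shibata reduction: the ketone binds to the oxazaborolidine boron with its alkenyl arm in the large-group position and catecholborane delivers hydride to one carbonyl face, so the (S)-catalyst should give the (9R) alcohol by reagent control, with 1,2-selectivity and without touching the alkene.

**Step 15**
Reactants: 23 allylic alcohol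
Product: 24 (9R) acetate
Conditions: Ac2O, pyridine, DMAP (cat.), CH2Cl2, 0 → 25 °C
Reagents that add atoms: acetic anhydride (CC(=O)OC(C)=O)
Why: DMAP-catalysed acetylation of the only free hydroxyl gives the C9 acetate with retention.

**Step 16**
Reactants: 24 acetate
Product: 25 C1 alcohol (C4–OTBS, C9–OAc)
Conditions: HF·pyridine, pyridine, THF, 0 °C
Reagents that add atoms: none
Why: Chemoselective desilylation: buffered HF·pyridine cleaves the triethylsilyl ether much faster than the bulkier TBS ether on the hindered axial C4 oxygen, and the allylic acetate should be stable under these mildly acidic conditions.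

**Step 17**
Reactants: 25 C1 alcohol; 26 angelic acid
Product: 28 C1 angelate (C4–OTBS), via mixed anhydride 27 (not isolated)
Conditions: 2,4,6-trichlorobenzoyl chloride, Et3N, toluene, 25 °C; then 25, toluene, 80 °C
Reagents that add atoms: none
Why: Yamaguchi-type esterification through the mixed anhydride without a nucleophilic catalyst: the C1 alcohol attacks the less hindered angeloyl carbonyl, and leaving out DMAP avoids the addition–elimination pathway that isomerises the Z (angelate) double bond to the E (tiglate) form.

**Step 18**
Reactants: 28 C1 angelate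
Product: 29 target, (1R,2S,4R,5S)-2-[(2R,4R)-4-acetoxy-6-methylhept-5-en-2-yl]-4-hydroxy-5-methylcyclohexyl (2Z)-2-methylbut-2-enoate
Conditions: HF·pyridine, THF, 0 → 25 °C
Reagents that add atoms: none
Why: Fluoride-mediated desilylation with HF·pyridine removes the TBS group from C4 while leaving the angelate, the allylic acetate and both alkenes intact, and no acyl migration is possible because no ester is vicinal to the freed hydroxyl.

**Compound list**
1 | (R)-(−)-carvone | CC1=CC[C@H](CC1=O)C(C)=C | starting material
2 | p-toluenesulfonohydrazide | Cc1ccc(cc1)S(=O)(=O)NN | starting material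
3 | carvone tosylhydrazone (hydrazone at C2) | CC1=CC[C@H](CC1=NNS(=O)(=O)c1ccc(C)cc1)C(C)=C | intermediate
4 | C2 vinyllithium of the triene (not isolated) | C1=C([Li])C(C)=CC[C@H]1C(C)=C | intermediate
5 | (R)-5-isopropenyl-2-methylcyclohexa-1,3-diene (p-mentha-1,5,8-triene) | C1=CC(C)=CC[C@H]1C(C)=C | intermediate
6 | (1R,4R,7S)-5-methyl-7-(prop-1-en-2-yl)-2,3-dioxabicyclo[2.2.2]oct-5-ene, O–O bridge anti to isopropenyl | O2[C@@H]1C=C(C)[C@H](O2)C[C@H]1C(C)=C | intermediate
7 | cis-ene-diol, both OH trans to isopropenyl | O[C@@H]1C=C(C)[C@H](O)C[C@H]1C(C)=C | intermediate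
8 | C8 alkyl-9-BBN with both hydroxyls as 9-BBN borinates (not isolated, C7 epimers) | B1(O[C@@H]2C=C(C)[C@H](OB3C4CCCC3CCC4)C[C@H]2C(C)CB2C3CCCC2CCC3)C2CCCC1CCC2 | intermediate
9 | ene-triol (C7 epimers) | O[C@@H]1C=C(C)[C@H](O)C[C@H]1C(C)CO | intermediate
10 | trans-fused lactol (not isolated, C7 epimers) | OC1O[C@@H]2C=C(C)[C@H](O)C[C@H]2C1C | intermediate
11 | hydroxy ene lactone (not isolated, C7 epimers) | O=C1O[C@@H]2C=C(C)[C@H](O)C[C@H]2C1C | intermediate
12 | enone lactone (C7 epimers) | O=C1O[C@@H]2C=C(C)C(=O)C[C@H]2C1C | intermediate
13 | saturated keto lactone (C3 and C7 epimers) | O=C1O[C@@H]2CC(C)C(=O)C[C@H]2C1C | intermediate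
14 | keto lactone, C3 methyl equatorial, C7 methyl cis to H6 | O=C1O[C@@H]2C[C@H](C)C(=O)C[C@H]2[C@@H]1C | intermediate
15 | hydroxy lactone, axial C4–OH | O=C1O[C@@H]2C[C@H](C)[C@H](O)C[C@H]2[C@@H]1C | intermediate
16 | C4 TBS ether lactone | O=C1O[C@@H]2C[C@H](C)[C@H](O[Si](C)(C)C(C)(C)C)C[C@H]2[C@@H]1C | intermediate
17 | diol (C1–OH, C8–OH, C4–OTBS) | O[C@@H]1C[C@H](C)[C@H](O[Si](C)(C)C(C)(C)C)C[C@H]1[C@H](C)CO | intermediate
18 | iodo alcohol (not isolated) | O[C@@H]1C[C@H](C)[C@H](O[Si](C)(C)C(C)(C)C)C[C@H]1[C@H](C)CI | intermediate
19 | C8 iodide, C1–OTES, C4–OTBS | CC[Si](CC)(CC)O[C@@H]1C[C@H](C)[C@H](O[Si](C)(C)C(C)(C)C)C[C@H]1[C@H](C)CI | intermediate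
20 | 3-methylbut-2-enoyl chloride | CC(C)=CC(Cl)=O | starting material
21 | C8 alkylzinc iodide (not isolated) | CC[Si](CC)(CC)O[C@@H]1C[C@H](C)[C@H](O[Si](C)(C)C(C)(C)C)C[C@H]1[C@H](C)C[Zn]I | intermediate
22 | C9 enone | CC[Si](CC)(CC)O[C@@H]1C[C@H](C)[C@H](O[Si](C)(C)C(C)(C)C)C[C@H]1[C@H](C)CC(=O)C=C(C)C | intermediate
23 | (9R) allylic alcohol | CC[Si](CC)(CC)O[C@@H]1C[C@H](C)[C@H](O[Si](C)(C)C(C)(C)C)C[C@H]1[C@H](C)C[C@H](C=C(C)C)O | intermediate
24 | (9R) acetate | CC[Si](CC)(CC)O[C@@H]1C[C@H](C)[C@H](O[Si](C)(C)C(C)(C)C)C[C@H]1[C@H](C)C[C@H](C=C(C)C)OC(C)=O | intermediate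
25 | C1 alcohol (C4–OTBS, C9–OAc) | O[C@@H]1C[C@H](C)[C@H](O[Si](C)(C)C(C)(C)C)C[C@H]1[C@H](C)C[C@H](C=C(C)C)OC(C)=O | intermediate
26 | angelic acid | C/C=C(/C)C(O)=O | starting material
27 | angelic 2,4,6-trichlorobenzoic mixed anhydride (not isolated) | C/C=C(/C)C(=O)OC(=O)c1c(Cl)cc(Cl)cc1Cl | intermediate
28 | C1 angelate, C4–OTBS | C/C=C(/C)C(=O)O[C@@H]1C[C@H](C)[C@H](O[Si](C)(C)C(C)(C)C)C[C@H]1[C@H](C)C[C@H](C=C(C)C)OC(C)=O | intermediate
29 | CNP0237033.1 | C/C=C(/C)C(=O)O[C@@H]1C[C@H](C)[C@H](O)C[C@H]1[C@H](C)C[C@H](C=C(C)C)OC(C)=O | target

Total step count: 18. Longest linear sequence: 18 steps (1 to 29).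

**Steps most likely to fail**

Step 3. Oxygen may add to the face syn to C6 to a larger extent than hoped, and ene reactions or aromatisation of the triene may consume material. The fallback reaches the same diol without a cycloaddition; it sets out from 1 and comes back at 7. Kinetic enolisation of 1 at C1 (LDA, THF, −78 °C) and hydroxylation with 2-(phenylsulfonyl)-3-phenyloxaziridine should give the hydroxy ketone F1, with the new hydroxyl anti to the isopropenyl group. Silylation (TBSCl, imidazole) gives the silyl ether F2. Nucleophilic epoxidation of the enone (H2O2, NaOH, MeOH), expected anti to the isopropenyl group, gives the epoxy ketone F3. Wharton transposition (N2H4·H2O, AcOH, MeOH) moves the oxygen to C4 and the alkene to C2=C3, giving the mono-silylated ene-diol F4. TBAF then releases 7.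

Step 12. The activated primary alcohol, or the iodide before it is silylated, may be attacked by the free C1 hydroxyl and close to a trans-fused tetrahydrofuran. The fallback removes the free hydroxyl before activation; it sets out from 17 and comes back at 19. Double silylation (TESOTf, 2,6-lutidine) gives the bis-TES ether F5. Selective solvolysis of the primary silyl ether (PPTS, MeOH–CH2Cl2, −10 °C) gives the primary alcohol F6, which carries the C1–OTES group. Appel iodination (I2, PPh3, imidazole) then gives 19.

Step 14. The catalyst may discriminate the two carbonyl faces poorly, because the beta-branched alkyl arm and the isobutenyl arm differ less in size than in standard substrates. The fallback replaces reagent control by separation and inversion; it sets out from 22 and comes back at 24. Luche reduction (NaBH4, CeCl3·7H2O, MeOH, −78 °C) gives 23 together with the (9S) alcohol F7, and the two are separated by chromatography. 23 is acetylated as in step 15. F7 is converted into the same acetate 24 by Mitsunobu inversion (AcOH, PPh3, DIAD, toluene, 0 °C).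

**Further compounds**
F1 | step 3 | trans-1-hydroxy ketone from carvone (OH at C1 anti to isopropenyl) | O[C@@H]1C(=O)C(C)=CC[C@H]1C(C)=C
F2 | step 3 | TBS ether of F1 | CC(C)(C)[Si](C)(C)O[C@@H]1C(=O)C(C)=CC[C@H]1C(C)=C
F3 | step 3 | C3–C4 epoxy ketone, epoxide anti to isopropenyl | CC(C)(C)[Si](C)(C)O[C@@H]1C(=O)[C@]2(C)O[C@@H]2C[C@H]1C(C)=C
F4 | step 3 | mono-TBS ene-diol (C1–OTBS, C4–OH) | CC(C)(C)[Si](C)(C)O[C@@H]1C=C(C)[C@H](O)C[C@H]1C(C)=C
F5 | step 12 | bis-TES ether of 17 | CC[Si](CC)(CC)O[C@@H]1C[C@H](C)[C@H](O[Si](C)(C)C(C)(C)C)C[C@H]1[C@H](C)CO[Si](CC)(CC)CC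
F6 | step 12 | primary alcohol with C1–OTES and C4–OTBS | CC[Si](CC)(CC)O[C@@H]1C[C@H](C)[C@H](O[Si](C)(C)C(C)(C)C)C[C@H]1[C@H](C)CO
F7 | step 14 | (9S) allylic alcohol, C9 epimer of 23 | CC[Si](CC)(CC)O[C@@H]1C[C@H](C)[C@H](O[Si](C)(C)C(C)(C)C)C[C@H]1[C@H](C)C[C@@H](C=C(C)C)O
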